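**Plan**

- Numbering (labdane): ring A = C1–C5 + C10, ring B = C5–C10; C17 on C8, C18 (CH3) and C19 (CH2OH) on C4, C20 on C10, side chain C11–C16 (butenolide C13–C16).
- Retrosynthesis, in order: C12–C13 (alkylation of a sulfenylated butyrolactone, then sulfoxide elimination); C8–C17 (homologation of an 8-ketone); C6–C7 (ring B); C9–C10 (Ireland–Claisen); C5–C6 and C10–C20 (enol triflate coupling, enolate methylation). This leaves 2-methylcyclohexane-1,3-dione, CH2O and 4-(benzyloxy)butanoic acid.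
- Forward: ring A is present from the start and is converted into a C5=C10 allylic ester. The [3,3] shift joins C9 to C10 and leaves an exocyclic C5=C6 methylene. Ring B is closed second, at C6–C7; C17 and the butenolide come last.
- Feature that allows the ring closure: C6 is the free CH2 terminus of a 1,1-disubstituted alkene whose inner carbon C5 lies between quaternary C4 and C10. C7 (a chloromethyl ketone carbon on C8) is six atoms away, so a C7 α-keto radical can only close 6-endo to ring B, leaving a tertiary C5 radical under the axial C10 methyl.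
- Stereochemistry: C3/C4 from a catalyst-controlled CBS desymmetrisation; C10 and C9 from the chair Ireland–Claisen; C5 from hydrogen-atom delivery in the ring-closing step; C8 from base equilibration of the 17-aldehyde.

Key step: step 11

Remark: TBS = t-BuMe2Si, TBDPS = t-BuPh2Si, Bn = benzyl; C-numbers in the text are the labdane numbers defined above.

**Route**

Step 1
Reactants: 1 2-methylcyclohexane-1,3-dione
Product: 2 2-(hydroxymethyl)-2-methylcyclohexane-1,3-dione
Conditions: 37 % aq. CH2O, NaHCO3 (cat.), THF/H2O, 0 °C → rt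
Reagents that add atoms: formaldehyde C=O
Why: Aldol addition of the doubly activated C2 enolate to formaldehyde forms the C–C bond at carbon (no O-alkylation as with chloromethyl ethers) and gives the future C4 its C19 arm; the dione stays symmetric, so no stereocentre arises.

Step 2
Reactants: 2 2-(hydroxymethyl)-2-methylcyclohexane-1,3-dione
Product: 3 2-(TBDPSOCH2)-2-methylcyclohexane-1,3-dione
Conditions: t-BuPh2SiCl, imidazole, DMF, 0 °C → rt
Reagents that add atoms: tert-butyl(chloro)diphenylsilane CC(C)(C)[Si](Cl)(c1ccccc1)c1ccccc1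
Why: Imidazole-promoted silylation of the primary alcohol blocks retro-aldol loss of formaldehyde and makes the CH2OR arm much larger than the methyl group for the next step.

Step 3
Reactants: 3 2-(TBDPSOCH2)-2-methylcyclohexane-1,3-dione
Product: 4 (2R,3R)-2-(TBDPSOCH2)-3-hydroxy-2-methylcyclohexan-1-one
Conditions: (S)-1-methyl-3,3-diphenyltetrahydro-1H,3H-pyrrolo[1,2-c][1,3,2]oxazaborole ((S)-Me-CBS, cat.), BH3·SMe2 (substoichiometric in hydride), THF, −30 °C; MeOH quench
Reagents that add atoms: none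
Why: Corey–Bakshi–Shibata reduction desymmetrises the prochiral dione: the catalyst fixes the carbinol configuration (quaternary carbon as the large group), and hydride should come from the carbonyl face syn to methyl and anti to CH2OTBDPS, which selects one enantiotopic carbonyl and sets C3 (R) and C4 (R) together with OH cis to CH2OTBDPS.

Step 4
Reactants: 4 (2R,3R)-2-(TBDPSOCH2)-3-hydroxy-2-methylcyclohexan-1-one
Product: 5 (2R,3R)-3-(TBSO)-2-(TBDPSOCH2)-2-methylcyclohexan-1-one
Conditions: t-BuMe2SiOSO2CF3, 2,6-lutidine, CH2Cl2, −78 → 0 °C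
Reagents that add atoms: tert-butyldimethylsilyl trifluoromethanesulfonate CC(C)(C)[Si](C)(C)OS(=O)(=O)C(F)(F)F
Why: The silyl triflate protects the hindered secondary alcohol next to the quaternary carbon without touching the ketone.

Step 5
Reactants: 5 (2R,3R)-3-(TBSO)-2-(TBDPSOCH2)-2-methylcyclohexan-1-one
Product: 6 (2R,3R,6RS)-3-(TBSO)-2-(TBDPSOCH2)-2,6-dimethylcyclohexan-1-one
Conditions: LiN(i-Pr)2, THF, −78 °C; MeI, −78 → 0 °C
Reagents that add atoms: iodomethane CI
Why: The ketone can enolise only toward C10 because the other α-carbon is quaternary, so enolate methylation installs C20 regiospecifically; the new centre is of no consequence since it becomes sp2 in step 6.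

Step 6
Reactants: 6 (2R,3R,6RS)-3-(TBSO)-2-(TBDPSOCH2)-2,6-dimethylcyclohexan-1-one
Product: 7 (5R,6R)-5-(TBSO)-6-(TBDPSOCH2)-2,6-dimethylcyclohex-1-en-1-yl trifluoromethanesulfonate
Conditions: KN(SiMe3)2, THF, −78 → 0 °C; PhN(SO2CF3)2
Reagents that add atoms: N-phenylbis(trifluoromethanesulfonimide) O=S(=O)(N(c1ccccc1)S(=O)(=O)C(F)(F)F)C(F)(F)F
Why: The single remaining α-hydrogen gives the tetrasubstituted enolate, and O-sulfonylation then affords the C5=C10 enol triflate as the only possible regioisomer.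

Step 7
Reactants: 7 (5R,6R)-5-(TBSO)-6-(TBDPSOCH2)-2,6-dimethylcyclohex-1-en-1-yl trifluoromethanesulfonate
Product: 8 [(5R,6R)-5-(TBSO)-6-(TBDPSOCH2)-2,6-dimethylcyclohex-1-en-1-yl]methanol
Conditions: Bu3SnCH2OH, Pd(PPh3)4 (cat.), LiCl, 1,4-dioxane, 100 °C
Reagents that add atoms: (tributylstannyl)methanol CCCC[Sn](CCCC)(CCCC)CO
Why: Stille coupling of the enol triflate with the hydroxymethyl stannane attaches C6 to C5 as an allylic alcohol while retaining the tetrasubstituted C5=C10 alkene.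

Step 8
Reactants: 8 [(5R,6R)-5-(TBSO)-6-(TBDPSOCH2)-2,6-dimethylcyclohex-1-en-1-yl]methanol + 9 4-(benzyloxy)butanoic acid
Product: 10 [(5R,6R)-5-(TBSO)-6-(TBDPSOCH2)-2,6-dimethylcyclohex-1-en-1-yl]methyl 4-(benzyloxy)butanoate
Conditions: N,N'-dicyclohexylcarbodiimide, 4-(dimethylamino)pyridine (cat.), CH2Cl2, 0 °C → rt
Reagents that add atoms: none
Why: Steglich esterification joins the primary allylic alcohol to the acid that carries C8, C9, C11 and C12 under neutral conditions.

Step 9
Reactants: 10 [(5R,6R)-5-(TBSO)-6-(TBDPSOCH2)-2,6-dimethylcyclohex-1-en-1-yl]methyl 4-(benzyloxy)butanoate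
Product: 13 (2S)-4-(benzyloxy)-2-[(1S,3R,4R)-4-(TBSO)-3-(TBDPSOCH2)-1,3-dimethyl-2-methylidenecyclohexyl]butanoic acid, via silyl ketene acetal 11 (not isolated), via trimethylsilyl ester 12 (not isolated)
Conditions: LiN(i-Pr)2, THF/DMPU, −78 °C; Me3SiCl, Et3N, −78 °C → rt, then 60 °C; 1 M aq. HCl work-up
Reagents that add atoms: none
Why: Ireland–Claisen rearrangement: enolisation in THF/DMPU should give the ketene acetal with C11 cis to OSiMe3; the chair [3,3] shift across the tetrasubstituted C5=C10 alkene then forms C9–C10 on the ring face carrying the C4 methyl (anti to CH2OTBDPS and OTBS), which sets C10, while the pseudo-equatorial C11 in the chair sets C9 relative to C10; the allyl transposition leaves the exocyclic C5=C6 methylene.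

Step 10
Reactants: 13 (2S)-4-(benzyloxy)-2-[(1S,3R,4R)-4-(TBSO)-3-(TBDPSOCH2)-1,3-dimethyl-2-methylidenecyclohexyl]butanoic acid
Product: 16 (3S)-5-(benzyloxy)-1-chloro-3-[(1S,3R,4R)-4-(TBSO)-3-(TBDPSOCH2)-1,3-dimethyl-2-methylidenecyclohexyl]pentan-2-one, via acid chloride 14 (not isolated), via diazoketone 15 (not isolated)
Conditions: (COCl)2, DMF (cat.), CH2Cl2, 0 °C → rt; CH2N2 (excess), Et2O, 0 °C; HCl (2 M in Et2O), 0 °C
Reagents that add atoms: diazomethane C=[N+]=[N-]; hydrogen chloride Cl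
Why: Arndt–Eistert-type acylation of diazomethane followed by Nierenstein-type addition of HCl with loss of N2 attaches C7 to C8 as a chloromethyl ketone under base-free conditions that should leave C9 untouched.

Step 11
Reactants: 16 (3S)-5-(benzyloxy)-1-chloro-3-[(1S,3R,4R)-4-(TBSO)-3-(TBDPSOCH2)-1,3-dimethyl-2-methylidenecyclohexyl]pentan-2-one
Product: 17 (1S,4aS,5R,6R,8aR)-1-[2-(benzyloxy)ethyl]-6-(TBSO)-5-(TBDPSOCH2)-5,8a-dimethyloctahydronaphthalen-2(1H)-one
Conditions: (Me3Si)3SiH (syringe pump), 2,2'-azobis(2-methylpropionitrile) (cat.), PhMe, 90 °C, high dilution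
Reagents that add atoms: none
Why: Chlorine-atom abstraction from 16 by the silyl radical gives the electrophilic C7 α-keto radical, which adds to the CH2 terminus C6 of the electron-rich exocyclic C5=C6 alkene; the resulting tertiary C5 radical abstracts hydrogen from the silane and carries the chain. The closest known reaction type is the reductive 6-endo cyclisation of α-carbonyl radicals onto 1,1-disubstituted alkenes. Ring B closes in the 6-endo-trig mode, because the 5-exo alternative would join C7 to C5, a carbon flanked by two quaternary centres, and would give a primary radical. The only new stereocentre, C5, is controlled by the C10 methyl, which stands over one face of the planar C5 radical and is reinforced on that face by the C4 CH2OTBDPS arm, so hydrogen should be delivered to the opposite face and the ring fusion should become trans (C5–H anti to C20). The step needs cyclisation to outrun direct reduction of the C7 radical, which is addressed by slow addition at high dilution of a silane that donates hydrogen more slowly than a stannane, and it needs C9 to stay intact, which the neutral conditions secure.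

Step 12
Reactants: 17 (1S,4aS,5R,6R,8aR)-1-[2-(benzyloxy)ethyl]-6-(TBSO)-5-(TBDPSOCH2)-5,8a-dimethyloctahydronaphthalen-2(1H)-one
Product: 18 8-(methoxymethylidene) derivative of 17 (E/Z mixture)
Conditions: Ph3P(CH2OMe)Cl, KN(SiMe3)2, THF, 0 °C → rt
Reagents that add atoms: (methoxymethyl)triphenylphosphonium chloride COC[P+](c1ccccc1)(c1ccccc1)c1ccccc1.[Cl-]
Why: Wittig methoxymethylenation of the only carbonyl introduces C17 as an enol ether; preformed ylide at low temperature limits enolisation toward C9, whose equatorial side chain is in any case the more stable epimer.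

Step 13
Reactants: 18 8-(methoxymethylidene) derivative of 17 (E/Z mixture)
Product: 21 (8S)-17-alcohol [C8–CH2OH equatorial; 12-OBn; 3-OTBS; 19-OTBDPS], via aldehyde epimer mixture 19 (not isolated), via equatorial aldehyde 20 (not isolated)
Conditions: 1 M aq. HCl, THF, rt; K2CO3, MeOH, rt; NaBH4, 0 °C
Reagents that add atoms: water O
Why: Enol ether hydrolysis gives the 17-aldehyde as C8 epimers, base equilibration through the enolate should funnel both into the equatorial aldehyde because an axial CHO would be syn-diaxial to the C10 methyl (stereoconvergent setting of C8, trans to the C9 chain), and borohydride then reduces the aldehyde.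

Step 14
Reactants: 21 (8S)-17-alcohol [C8–CH2OH equatorial; 12-OBn; 3-OTBS; 19-OTBDPS]
Product: 22 17-O-TBS ether of 21
Conditions: t-BuMe2SiCl, imidazole, DMF, rt
Reagents that add atoms: tert-butyl(chloro)dimethylsilane CC(C)(C)[Si](C)(C)Cl
Why: Silylation of the primary alcohol keeps C17–OH apart from the C12 oxygen that is unmasked next.

Step 15
Reactants: 22 17-O-TBS ether of 21
Product: 23 12-alcohol [3,17-bis-OTBS; 19-OTBDPS]
Conditions: H2 (1 atm), Pd/C, EtOAc, rt
Reagents that add atoms: none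
Why: Hydrogenolysis cleaves the benzyl ether selectively, since 22 has no alkene and silyl ethers are inert to these conditions.

Step 16
Reactants: 23 12-alcohol [3,17-bis-OTBS; 19-OTBDPS]
Product: 24 12-iodide [3,17-bis-OTBS; 19-OTBDPS]
Conditions: I2, PPh3, imidazole, CH2Cl2, 0 °C → rt
Reagents that add atoms: iodine II
Why: Appel-type iodination converts the unhindered primary alcohol into the iodide by SN2 displacement of the oxyphosphonium group.

Step 17
Reactants: 25 3-bromooxolan-2-one + 26 benzenethiol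
Product: 27 3-(phenylsulfanyl)oxolan-2-one
Conditions: Et3N, CH2Cl2, 0 °C → rt
Reagents that add atoms: none
Why: SN2 displacement of the activated α-bromide by thiolate gives the sulfenylated lactone that serves as a butenolide α-anion equivalent.

Step 18
Reactants: 24 12-iodide [3,17-bis-OTBS; 19-OTBDPS] + 27 3-(phenylsulfanyl)oxolan-2-one
Product: 28 3-alkyl-3-(phenylsulfanyl)oxolan-2-one (C12–C13 coupled; C13 epimers)
Conditions: LiN(i-Pr)2, THF, −78 °C (27); then 24, HMPA, −78 °C → rt
Reagents that add atoms: none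
Why: The sulfur-stabilised lactone enolate is alkylated at carbon by the primary iodide, forming C12–C13; the new centre is lost in step 19.

Step 19
Reactants: 28 3-alkyl-3-(phenylsulfanyl)oxolan-2-one (C12–C13 coupled; C13 epimers)
Product: 30 3,17-bis-O-TBS-19-O-TBDPS-14-deoxy-17-hydroxyandrographolide, via sulfoxide 29 (not isolated)
Conditions: mCPBA (1 equiv), CH2Cl2, −78 → 0 °C; then PhMe, NaHCO3, 110 °C
Reagents that add atoms: none
Why: Sulfide oxidation followed by thermal syn-elimination of the sulfoxide (dehydrosulfenylation) takes the ring β-hydrogen, as is usual for α-alkyl-α-sulfinyl lactones, and gives the endocyclic C13=C14 butenolide.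

Step 20
Reactants: 30 3,17-bis-O-TBS-19-O-TBDPS-14-deoxy-17-hydroxyandrographolide
Product: 31 14-deoxy-17-hydroxyandrographolide
Conditions: HF·pyridine, THF/pyridine, 0 °C → rt
Reagents that add atoms: none
Why: Fluoride-driven cleavage of the three silyl ethers under mildly acidic conditions should release the triol without opening or isomerising the butenolide.

**Compound list**

1 | 2-methylcyclohexane-1,3-dione | CC1C(=O)CCCC1=O | starting material
2 | 2-(hydroxymethyl)-2-methylcyclohexane-1,3-dione | CC1(CO)C(=O)CCCC1=O | intermediate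
3 | 2-(TBDPSOCH2)-2-methylcyclohexane-1,3-dione | CC1(CO[Si](c2ccccc2)(c2ccccc2)C(C)(C)C)C(=O)CCCC1=O | intermediate
4 | (2R,3R)-2-(TBDPSOCH2)-3-hydroxy-2-methylcyclohexan-1-one | C[C@]1(CO[Si](c2ccccc2)(c2ccccc2)C(C)(C)C)C(=O)CCC[C@H]1O | intermediate
5 | (2R,3R)-3-(TBSO)-2-(TBDPSOCH2)-2-methylcyclohexan-1-one | C[C@]1(CO[Si](c2ccccc2)(c2ccccc2)C(C)(C)C)C(=O)CCC[C@H]1O[Si](C)(C)C(C)(C)C | intermediate
6 | (2R,3R,6RS)-3-(TBSO)-2-(TBDPSOCH2)-2,6-dimethylcyclohexan-1-one | C[C@]1(CO[Si](c2ccccc2)(c2ccccc2)C(C)(C)C)C(=O)C(C)CC[C@H]1O[Si](C)(C)C(C)(C)C | intermediate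
7 | (5R,6R)-5-(TBSO)-6-(TBDPSOCH2)-2,6-dimethylcyclohex-1-en-1-yl trifluoromethanesulfonate | C[C@]1(CO[Si](c2ccccc2)(c2ccccc2)C(C)(C)C)C(OS(=O)(=O)C(F)(F)F)=C(C)CC[C@H]1O[Si](C)(C)C(C)(C)C | intermediate
8 | [(5R,6R)-5-(TBSO)-6-(TBDPSOCH2)-2,6-dimethylcyclohex-1-en-1-yl]methanol | C[C@]1(CO[Si](c2ccccc2)(c2ccccc2)C(C)(C)C)C(CO)=C(C)CC[C@H]1O[Si](C)(C)C(C)(C)C | intermediate
9 | 4-(benzyloxy)butanoic acid | OC(=O)CCCOCc1ccccc1 | starting material
10 | [(5R,6R)-5-(TBSO)-6-(TBDPSOCH2)-2,6-dimethylcyclohex-1-en-1-yl]methyl 4-(benzyloxy)butanoate | C[C@]1(CO[Si](c2ccccc2)(c2ccccc2)C(C)(C)C)C(COC(=O)CCCOCc2ccccc2)=C(C)CC[C@H]1O[Si](C)(C)C(C)(C)C | intermediate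
11 | (Z)-O-trimethylsilyl ketene acetal of ester 10 (C11 cis to OSiMe3) | C[C@]1(CO[Si](c2ccccc2)(c2ccccc2)C(C)(C)C)C(CO/C(O[Si](C)(C)C)=C/CCOCc2ccccc2)=C(C)CC[C@H]1O[Si](C)(C)C(C)(C)C | intermediate
12 | trimethylsilyl ester of acid 13 | C[C@]1(CO[Si](c2ccccc2)(c2ccccc2)C(C)(C)C)C(=C)[C@](C)([C@H](CCOCc2ccccc2)C(=O)O[Si](C)(C)C)CC[C@H]1O[Si](C)(C)C(C)(C)C | intermediate
13 | (2S)-4-(benzyloxy)-2-[(1S,3R,4R)-4-(TBSO)-3-(TBDPSOCH2)-1,3-dimethyl-2-methylidenecyclohexyl]butanoic acid | C[C@]1(CO[Si](c2ccccc2)(c2ccccc2)C(C)(C)C)C(=C)[C@](C)([C@H](CCOCc2ccccc2)C(=O)O)CC[C@H]1O[Si](C)(C)C(C)(C)C | intermediate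
14 | acid chloride of 13 | C[C@]1(CO[Si](c2ccccc2)(c2ccccc2)C(C)(C)C)C(=C)[C@](C)([C@H](CCOCc2ccccc2)C(=O)Cl)CC[C@H]1O[Si](C)(C)C(C)(C)C | intermediate
15 | diazomethyl ketone from 14 | C[C@]1(CO[Si](c2ccccc2)(c2ccccc2)C(C)(C)C)C(=C)[C@](C)([C@H](CCOCc2ccccc2)C(=O)C=[N+]=[N-])CC[C@H]1O[Si](C)(C)C(C)(C)C | intermediate
16 | (3S)-5-(benzyloxy)-1-chloro-3-[(1S,3R,4R)-4-(TBSO)-3-(TBDPSOCH2)-1,3-dimethyl-2-methylidenecyclohexyl]pentan-2-one | C[C@]1(CO[Si](c2ccccc2)(c2ccccc2)C(C)(C)C)C(=C)[C@](C)([C@H](CCOCc2ccccc2)C(=O)CCl)CC[C@H]1O[Si](C)(C)C(C)(C)C | intermediate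
17 | (1S,4aS,5R,6R,8aR)-1-[2-(benzyloxy)ethyl]-6-(TBSO)-5-(TBDPSOCH2)-5,8a-dimethyloctahydronaphthalen-2(1H)-one (trans-decalin 8-ketone; C3, C4, C5, C9, C10 arranged as in the target) | C[C@]1(CO[Si](c3ccccc3)(c3ccccc3)C(C)(C)C)[C@H]2CCC(=O)[C@@H](CCOCc3ccccc3)[C@]2(C)CC[C@H]1O[Si](C)(C)C(C)(C)C | intermediate
18 | 8-(methoxymethylidene) derivative of 17 (E/Z mixture) | C[C@]1(CO[Si](c3ccccc3)(c3ccccc3)C(C)(C)C)[C@H]2CCC(=COC)[C@@H](CCOCc3ccccc3)[C@]2(C)CC[C@H]1O[Si](C)(C)C(C)(C)C | intermediate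
19 | 17-aldehyde from 18, mixture of C8 epimers | C[C@]1(CO[Si](c3ccccc3)(c3ccccc3)C(C)(C)C)[C@H]2CCC(C=O)[C@@H](CCOCc3ccccc3)[C@]2(C)CC[C@H]1O[Si](C)(C)C(C)(C)C | intermediate
20 | (8S)-17-aldehyde (CHO equatorial, trans to the C9 chain) | C[C@]1(CO[Si](c3ccccc3)(c3ccccc3)C(C)(C)C)[C@H]2CC[C@H](C=O)[C@@H](CCOCc3ccccc3)[C@]2(C)CC[C@H]1O[Si](C)(C)C(C)(C)C | intermediate
21 | (8S)-17-alcohol, 12-O-benzyl, 3-O-TBS, 19-O-TBDPS | C[C@]1(CO[Si](c3ccccc3)(c3ccccc3)C(C)(C)C)[C@H]2CC[C@H](CO)[C@@H](CCOCc3ccccc3)[C@]2(C)CC[C@H]1O[Si](C)(C)C(C)(C)C | intermediate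
22 | 17-O-TBS ether of 21 | C[C@]1(CO[Si](c3ccccc3)(c3ccccc3)C(C)(C)C)[C@H]2CC[C@H](CO[Si](C)(C)C(C)(C)C)[C@@H](CCOCc3ccccc3)[C@]2(C)CC[C@H]1O[Si](C)(C)C(C)(C)C | intermediate
23 | 12-alcohol (3,17-bis-O-TBS, 19-O-TBDPS) | C[C@]1(CO[Si](c3ccccc3)(c3ccccc3)C(C)(C)C)[C@H]2CC[C@H](CO[Si](C)(C)C(C)(C)C)[C@@H](CCO)[C@]2(C)CC[C@H]1O[Si](C)(C)C(C)(C)C | intermediate
24 | 12-iodide (3,17-bis-O-TBS, 19-O-TBDPS) | C[C@]1(CO[Si](c3ccccc3)(c3ccccc3)C(C)(C)C)[C@H]2CC[C@H](CO[Si](C)(C)C(C)(C)C)[C@@H](CCI)[C@]2(C)CC[C@H]1O[Si](C)(C)C(C)(C)C | intermediate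
25 | 3-bromooxolan-2-one (α-bromo-γ-butyrolactone, racemic) | BrC1CCOC1=O | starting material
26 | benzenethiol | Sc1ccccc1 | starting material
27 | 3-(phenylsulfanyl)oxolan-2-one (racemic) | O=C1OCCC1Sc1ccccc1 | intermediate
28 | 3-alkyl-3-(phenylsulfanyl)oxolan-2-one from 24 and 27 (C13 epimers) | C[C@]1(CO[Si](c3ccccc3)(c3ccccc3)C(C)(C)C)[C@H]2CC[C@H](CO[Si](C)(C)C(C)(C)C)[C@@H](CCC3(Sc4ccccc4)CCOC3=O)[C@]2(C)CC[C@H]1O[Si](C)(C)C(C)(C)C | intermediate
29 | sulfoxide of 28 (diastereomer mixture) | C[C@]1(CO[Si](c3ccccc3)(c3ccccc3)C(C)(C)C)[C@H]2CC[C@H](CO[Si](C)(C)C(C)(C)C)[C@@H](CCC3(S(=O)c4ccccc4)CCOC3=O)[C@]2(C)CC[C@H]1O[Si](C)(C)C(C)(C)C | intermediate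
30 | 3,17-bis-O-TBS-19-O-TBDPS-14-deoxy-17-hydroxyandrographolide | C[C@]1(CO[Si](c3ccccc3)(c3ccccc3)C(C)(C)C)[C@H]2CC[C@H](CO[Si](C)(C)C(C)(C)C)[C@@H](CCC3=CCOC3=O)[C@]2(C)CC[C@H]1O[Si](C)(C)C(C)(C)C | intermediate
31 | 14-deoxy-17-hydroxyandrographolide, 3-[2-[(1R,2S,4aS,5R,6R,8aS)-6-hydroxy-2,5-bis(hydroxymethyl)-5,8a-dimethyldecahydronaphthalen-1-yl]ethyl]furan-2(5H)-one | C[C@]1(CO)[C@H]2CC[C@H](CO)[C@@H](CCC3=CCOC3=O)[C@]2(C)CC[C@H]1O | target

**Step count**

Total: 20 steps. Longest linear sequence: 19 steps (steps 1–16 and 18–20; step 17 is a one-step branch).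

**Steps most likely to fail, with fallbacks**

Step 11. The C7 radical may abstract hydrogen before it cyclises, giving the uncyclised methyl ketone, or hydrogen transfer to the C5 radical may be insufficiently face-selective. The fallback closes the ring oxidatively with no hydrogen donor present and sets C5 in a separate step. It sets out from acid 13. MeLi (excess, Et2O, 0 °C) should give the methyl ketone F1. LiN(i-Pr)2/Me3SiCl at −78 °C should give the kinetic trimethylsilyl enol ether F2. Oxidation with (NH4)2Ce(NO3)6/NaHCO3 in MeCN should generate the same α-keto radical, which closes 6-endo on C6; oxidation of the C5 radical and loss of a C6 proton would give the Δ5(6)-octalin-8-one F3. Mukaiyama-type hydrogen-atom-transfer hydrogenation of the trisubstituted alkene (Mn(dpm)3, PhSiH3, t-BuOOH, i-PrOH) should then give the more stable trans ring fusion. The fallback comes back to the route at ketone 17.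

Step 9. The α-branched ketene acetal may decompose or fragment before the congested [3,3] shift across the tetrasubstituted alkene takes place, or enolate geometry may be poorly controlled so that C9 forms as a mixture. The fallback separates C–C bond formation at C10 from introduction of the side chain. It sets out from allylic alcohol 8. Johnson–Claisen rearrangement (MeC(OEt)3, EtCO2H cat., 140 °C) passes through an unsubstituted, less hindered ketene acetal and should give the ethyl ester F4 with the same C10 configuration and the exocyclic methylene. Enolate alkylation (LiN(i-Pr)2, THF/HMPA, then 2-(benzyloxy)ethyl iodide) would give the α-alkylated ethyl ester F5 as C9 epimers. Chloromethyllithium generated in situ (ICH2Cl, MeLi·LiBr, THF, −78 °C) converts the ester directly into the chloromethyl ketone. The fallback comes back to the route at 16, as a C9 mixture; after step 11 this would be equilibrated with base at ketone 17, where the equatorial C9 chain is the more stable epimer.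

Step 7. Transmetalation of the hydroxymethyl stannane to the hindered, tetrasubstituted alkenylpalladium may be too slow, so that reduction or decomposition of the triflate competes. The fallback replaces the tin reagent by CO insertion, which is little affected by steric hindrance. It sets out from triflate 7. Methoxycarbonylation (Pd(OAc)2, PPh3, CO, MeOH, Et3N, DMF, 60 °C) should give the methyl enoate F6, and i-Bu2AlH (CH2Cl2, −78 °C) reduces it to the allylic alcohol. The fallback comes back to the route at 8.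

Further compounds
F1 | step 11 | methyl ketone from acid 13 (CO2H replaced by COCH3) | C[C@]1(CO[Si](c2ccccc2)(c2ccccc2)C(C)(C)C)C(=C)[C@](C)([C@H](CCOCc2ccccc2)C(C)=O)CC[C@H]1O[Si](C)(C)C(C)(C)C
F2 | step 11 | kinetic trimethylsilyl enol ether of F1 | C[C@]1(CO[Si](c2ccccc2)(c2ccccc2)C(C)(C)C)C(=C)[C@](C)([C@H](CCOCc2ccccc2)C(=C)O[Si](C)(C)C)CC[C@H]1O[Si](C)(C)C(C)(C)C
F3 | step 11 | Δ5(6)-octalin-8-one (5,6-didehydro analogue of 17) | C[C@]1(CO[Si](c3ccccc3)(c3ccccc3)C(C)(C)C)C2=CCC(=O)[C@@H](CCOCc3ccccc3)[C@]2(C)CC[C@H]1O[Si](C)(C)C(C)(C)C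
F4 | step 9 | ethyl 2-[(1S,3R,4R)-4-(TBSO)-3-(TBDPSOCH2)-1,3-dimethyl-2-methylidenecyclohexyl]acetate | C[C@]1(CO[Si](c2ccccc2)(c2ccccc2)C(C)(C)C)C(=C)[C@](C)(CC(=O)OCC)CC[C@H]1O[Si](C)(C)C(C)(C)C
F5 | step 9 | ethyl ester of acid 13 as a mixture of C9 epimers | C[C@]1(CO[Si](c2ccccc2)(c2ccccc2)C(C)(C)C)C(=C)[C@](C)(C(CCOCc2ccccc2)C(=O)OCC)CC[C@H]1O[Si](C)(C)C(C)(C)C
F6 | step 7 | methyl (5R,6R)-5-(TBSO)-6-(TBDPSOCH2)-2,6-dimethylcyclohex-1-ene-1-carboxylate | C[C@]1(CO[Si](c2ccccc2)(c2ccccc2)C(C)(C)C)C(C(=O)OC)=C(C)CC[C@H]1O[Si](C)(C)C(C)(C)C
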